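**Retrosynthetic overview**
- The terminal alkyne comes from a one-carbon (Seyferth–Gilbert) homologation of an (E)-enal; the enal comes from Wittig opening of a lactol, itself from a cis-fused bicyclic γ-lactone.
- The C–Br bond comes from SN2 bromination (inversion) of a (1S)-homoallylic alcohol; that alcohol and its (E)-alkene come from a Felkin-selective Hosomi–Sakurai addition of 3-(trimethylsilyl)pent-1-ene to a lactone aldehyde.
- The aldehyde comes from ozonolysis of a vinyl lactone, made by desymmetrising PdCl2-catalysed oxycarbonylation of C2-symmetric (3R,5R)-hepta-1,6-diene-3,5-diol.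
- The diene diol comes from (2R,4R)-1,5-dichloropentane-2,4-diol by double one-carbon homologation with a sulfonium ylide.
- Ring order: the oxolane ring and a temporary fused γ-lactone ring are formed together in one step; the lactone ring is later opened (reduction, Wittig); no other ring is made.

Assumption: (2R,4R)-1,5-dichloropentane-2,4-diol, (E)-1-chloropent-2-ene and dimethyl (diazomethyl)phosphonate are taken as catalogue chemicals.

**Route**

Step 1
Reactants: 1 (2R,4R)-1,5-dichloropentane-2,4-diol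
Product: 3 (3R,5R)-hepta-1,6-diene-3,5-diol, via bis-epoxide 2 (not isolated)
Conditions: Me3S+ I− (8 equiv), n-BuLi (8 equiv), THF, −20 °C → rt
Reagents that add atoms: trimethylsulfonium iodide, C[S+](C)C.[I-]
Why: Base closes each chlorohydrin to the epoxide without touching the carbinol C–O bond, and dimethylsulfonium methylide then opens the terminal carbon and eliminates dimethyl sulfide (epoxide-to-allylic-alcohol one-carbon homologation), so both R centres are carried over unchanged.

Step 2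
Reactants: 3 (3R,5R)-hepta-1,6-diene-3,5-diol
Product: 4 (3aR,5R,6aR)-5-ethenylhexahydrofuro[3,2-b]furan-2(3H)-one
Conditions: PdCl2 (10 mol %), CuCl2 (3 equiv), NaOAc (3 equiv), CO (1 atm), AcOH, rt
Reagents that add atoms: carbon monoxide, [C-]#[O+]
Why: Semmelhack-type intramolecular alkoxycarbonylation–lactonisation, in which divalent palladium triggers 5-exo attack of the remote OH on the alkene, CO inserts and the neighbouring allylic OH closes the γ-lactone, forcing the new C–C bond cis to that oxygen (new centre 3aR); the C2 symmetry makes both hydroxyl/alkene pairings give the same product, the anti-diol places the vinyl group on the same face, and CuCl2 reoxidises zerovalent palladium.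

Step 3
Reactants: 4 (3aR,5R,6aR)-5-ethenylhexahydrofuro[3,2-b]furan-2(3H)-one
Product: 6 (3aR,5R,6aR)-2-oxohexahydrofuro[3,2-b]furan-5-carbaldehyde, via ozonide 5 (not isolated)
Conditions: O3, CH2Cl2, −78 °C; then PPh3, −78 °C → rt; short silica pad, used at once
Reagents that add atoms: ozone, [O-][O+]=O
Why: Ozonolysis with reductive work-up cleaves the only alkene to the aldehyde under neutral conditions, so the α-alkoxy stereocentre is not epimerised.

Step 4
Reactants: 7 (E)-1-chloropent-2-ene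
Product: 8 rac-3-(trimethylsilyl)pent-1-ene
Conditions: Me3SiSiMe3, MeLi, HMPA–THF, 0 °C; CuI, −60 °C; then 7, −60 °C → rt; distillation
Reagents that add atoms: hexamethyldisilane, C[Si](C)(C)[Si](C)(C)C
Why: Trimethylsilylcopper substitutes the primary allylic chloride with allylic transposition (SN2′) to give the branched allylsilane, and the racemate suffices because its stereocentre is destroyed in the next step.

Step 5
Reactants: 6 (3aR,5R,6aR)-2-oxohexahydrofuro[3,2-b]furan-5-carbaldehyde; 8 rac-3-(trimethylsilyl)pent-1-ene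
Product: 9 (3aR,5R,6aR)-5-[(1S,3E)-1-hydroxyhex-3-en-1-yl]hexahydrofuro[3,2-b]furan-2(3H)-one
Conditions: 8 (2.5 equiv), BF3·OEt2 (1.5 equiv), CH2Cl2, −78 °C
Reagents that add atoms: none
Why: Hosomi–Sakurai allylation through an open transition state, where monodentate BF3 cannot chelate so the α-alkoxy aldehyde reacts in the Felkin–Anh sense to give the (1S) alcohol (OH anti to the ring oxygen), and anti-SE2′ attack with the ethyl group turned away from the alkene fixes the new double bond as E.

Step 6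
Reactants: 9 (3aR,5R,6aR)-5-[(1S,3E)-1-hydroxyhex-3-en-1-yl]hexahydrofuro[3,2-b]furan-2(3H)-one
Product: 10 (3aR,5R,6aR)-5-[(1R,3E)-1-bromohex-3-en-1-yl]hexahydrofuro[3,2-b]furan-2(3H)-one
Conditions: CBr4, (n-C8H17)3P, toluene, 70 °C
Reagents that add atoms: carbon tetrabromide, BrC(Br)(Br)Br
Why: Appel-type bromination in which the phosphine/CBr4 pair activates the hydroxyl and bromide displaces it by SN2 with inversion, turning (1S)-OH into (1R)-Br; the electron-rich trialkylphosphine at 70 °C is chosen because β-alkoxy secondary alcohols are sluggish.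

Step 7
Reactants: 10 (3aR,5R,6aR)-5-[(1R,3E)-1-bromohex-3-en-1-yl]hexahydrofuro[3,2-b]furan-2(3H)-one
Product: 11 (3aR,5R,6aR)-5-[(1R,3E)-1-bromohex-3-en-1-yl]hexahydrofuro[3,2-b]furan-2-ol (anomer mixture)
Conditions: i-Bu2AlH (1.1 equiv), CH2Cl2, −78 °C; aq. KNaC4H4O6 work-up
Reagents that add atoms: none
Why: Partial reduction of a γ-lactone with i-Bu2AlH at −78 °C stops at the lactol, and the secondary bromide and the alkene are inert under these conditions.

Step 8
Reactants: 11 (3aR,5R,6aR)-5-[(1R,3E)-1-bromohex-3-en-1-yl]hexahydrofuro[3,2-b]furan-2-ol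
Product: 12 (2E)-4-[(2R,3R,5R)-5-[(1R,3E)-1-bromohex-3-en-1-yl]-3-hydroxyoxolan-2-yl]but-2-enal
Conditions: Ph3P=CHCHO (1.5 equiv), benzene, 80 °C
Reagents that add atoms: (triphenylphosphoranylidene)acetaldehyde, O=CC=P(c1ccccc1)(c1ccccc1)c1ccccc1
Why: Wittig olefination of the open hydroxy-aldehyde form of the lactol with a stabilised ylide gives the (E)-enal selectively and frees the ring hydroxyl without touching any stereocentre.

Step 9
Reactants: 12 (2E)-4-[(2R,3R,5R)-5-[(1R,3E)-1-bromohex-3-en-1-yl]-3-hydroxyoxolan-2-yl]but-2-enal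
Product: 13 (2R,3R,5R)-5-[(1R,3E)-1-bromohex-3-en-1-yl]-2-[(2E)-4-oxobut-2-en-1-yl]oxolan-3-yl acetate
Conditions: Ac2O, pyridine, DMAP (cat.), CH2Cl2, 0 °C → rt
Reagents that add atoms: acetic anhydride, CC(=O)OC(C)=O
Why: DMAP-catalysed acetylation of the secondary alcohol, placed before the base-mediated step so that the free hydroxyl cannot add to the enal (oxa-Michael).

Step 10
Reactants: 13 (2R,3R,5R)-5-[(1R,3E)-1-bromohex-3-en-1-yl]-2-[(2E)-4-oxobut-2-en-1-yl]oxolan-3-yl acetate
Product: 15 trans-kumausyne, (2R,3R,5R)-5-[(1R,3E)-1-bromohex-3-en-1-yl]-2-[(2E)-pent-2-en-4-yn-1-yl]oxolan-3-yl acetate, via diazoalkene 14 (not isolated)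
Conditions: (MeO)2P(O)CHN2, KOtBu, THF, −78 °C → −30 °C
Reagents that add atoms: dimethyl (diazomethyl)phosphonate, COP(=O)(OC)C=[N+]=[N-]
Why: Seyferth–Gilbert homologation, in which a Horner–Wadsworth–Emmons-type condensation gives diazoalkene 14 that loses N2 with a 1,2-hydrogen shift to the terminal alkyne while the (E)-alkene is retained; at −78 °C the acetate and the secondary bromide survive the brief exposure to base.

**Compound list**
1 | (2R,4R)-1,5-dichloropentane-2,4-diol | ClC[C@H](O)C[C@@H](O)CCl | starting material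
2 | (2R,4R)-1,2:4,5-diepoxypentane (bis-epoxide) | C1O[C@@H]1C[C@@H]1CO1 | intermediate (not isolated)
3 | (3R,5R)-hepta-1,6-diene-3,5-diol | C=C[C@H](O)C[C@@H](O)C=C | intermediate
4 | (3aR,5R,6aR)-5-ethenylhexahydrofuro[3,2-b]furan-2(3H)-one | O=C1C[C@H]2O[C@@H](C=C)C[C@H]2O1 | intermediate
5 | (3aR,5R,6aR)-5-(1,2,4-trioxolan-3-yl)hexahydrofuro[3,2-b]furan-2(3H)-one (ozonide, epimer mixture at the trioxolane carbon) | O=C1C[C@H]2O[C@@H](C3OCOO3)C[C@H]2O1 | intermediate (not isolated)
6 | (3aR,5R,6aR)-2-oxohexahydrofuro[3,2-b]furan-5-carbaldehyde | O=C1C[C@H]2O[C@@H](C=O)C[C@H]2O1 | intermediate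
7 | (E)-1-chloropent-2-ene | CC/C=C/CCl | starting material
8 | rac-3-(trimethylsilyl)pent-1-ene | C=CC(CC)[Si](C)(C)C | intermediate
9 | (3aR,5R,6aR)-5-[(1S,3E)-1-hydroxyhex-3-en-1-yl]hexahydrofuro[3,2-b]furan-2(3H)-one | O=C1C[C@H]2O[C@@H]([C@@H](O)C/C=C/CC)C[C@H]2O1 | intermediate
10 | (3aR,5R,6aR)-5-[(1R,3E)-1-bromohex-3-en-1-yl]hexahydrofuro[3,2-b]furan-2(3H)-one | O=C1C[C@H]2O[C@@H]([C@H](Br)C/C=C/CC)C[C@H]2O1 | intermediate
11 | (3aR,5R,6aR)-5-[(1R,3E)-1-bromohex-3-en-1-yl]hexahydrofuro[3,2-b]furan-2-ol (anomer mixture) | OC1C[C@H]2O[C@@H]([C@H](Br)C/C=C/CC)C[C@H]2O1 | intermediate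
12 | (2E)-4-[(2R,3R,5R)-5-[(1R,3E)-1-bromohex-3-en-1-yl]-3-hydroxyoxolan-2-yl]but-2-enal | O=C/C=C/C[C@H]1O[C@@H]([C@H](Br)C/C=C/CC)C[C@H]1O | intermediate
13 | (2R,3R,5R)-5-[(1R,3E)-1-bromohex-3-en-1-yl]-2-[(2E)-4-oxobut-2-en-1-yl]oxolan-3-yl acetate | O=C/C=C/C[C@H]1O[C@@H]([C@H](Br)C/C=C/CC)C[C@H]1OC(C)=O | intermediate
14 | (2R,3R,5R)-5-[(1R,3E)-1-bromohex-3-en-1-yl]-2-[(2E)-5-diazopenta-2,4-dien-1-yl]oxolan-3-yl acetate (diazoalkene) | [N-]=[N+]=C=C/C=C/C[C@H]1O[C@@H]([C@H](Br)C/C=C/CC)C[C@H]1OC(C)=O | intermediate (not isolated)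
15 | trans-kumausyne, (2R,3R,5R)-5-[(1R,3E)-1-bromohex-3-en-1-yl]-2-[(2E)-pent-2-en-4-yn-1-yl]oxolan-3-yl acetate | C#C/C=C/C[C@H]1O[C@@H]([C@H](Br)C/C=C/CC)C[C@H]1OC(C)=O | target

**Step count**
Total steps: 10. Longest linear sequence: 9 (1 → 15 through steps 1–3 and 5–10; step 4 is a one-step side branch).

**Steps most likely to fail, with fallbacks**

Step 6 (bromination with inversion). SN2 at a secondary carbinol next to the ring oxygen is slow, and elimination to a diene or participation of the ring oxygen (ring expansion, retention) can compete. The fallback sets out from 9 and comes back at 10. Alcohol 9 is first converted with ClCH2SO2Cl and pyridine (CH2Cl2, 0 °C) into the isolable sulfonate (3aR,5R,6aR)-5-[(1S,3E)-1-(chloromethanesulfonyloxy)hex-3-en-1-yl]hexahydrofuro[3,2-b]furan-2(3H)-one F1. This sulfonate is then displaced in a separate SN2 step with LiBr in DMF at 50 °C to give 10 with inversion, so the displacement runs on a defined leaving group with free bromide instead of an oxyphosphonium species.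

Step 8 (Wittig on the lactol). The lactol may open slowly, the enal can react with a second ylide, and the free hydroxyl can add back to the enal. The fallback sets out from 11 and comes back at 15, avoiding any enal. Lactol 11 is treated with the lithium anion of diethyl [3-(trimethylsilyl)prop-2-yn-1-yl]phosphonate (LiN(SiMe3)2, THF, −78 → 0 °C) in a Horner–Wadsworth–Emmons reaction. This gives the silylated enyne (2R,3R,5R)-5-[(1R,3E)-1-bromohex-3-en-1-yl]-2-[(2E)-5-(trimethylsilyl)pent-2-en-4-yn-1-yl]oxolan-3-ol F2, with minor Z isomer removed by chromatography. K2CO3 in MeOH then removes the silyl group to give (2R,3R,5R)-5-[(1R,3E)-1-bromohex-3-en-1-yl]-2-[(2E)-pent-2-en-4-yn-1-yl]oxolan-3-ol F3, and Ac2O/pyridine/DMAP acetylates it to 15.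

Step 10 (alkyne formation beside an acetate and a secondary bromide). The base could cleave the acetate or attack the bromide. The fallback sets out from 11 and comes back at 15, building the enyne by cross-coupling under neutral conditions. Takai olefination of 11 (CrCl2, CHI3, THF, 0 °C → rt) gives (2R,3R,5R)-5-[(1R,3E)-1-bromohex-3-en-1-yl]-2-[(2E)-3-iodoprop-2-en-1-yl]oxolan-3-ol F4. Acetylation (Ac2O, pyridine, DMAP) gives (2R,3R,5R)-5-[(1R,3E)-1-bromohex-3-en-1-yl]-2-[(2E)-3-iodoprop-2-en-1-yl]oxolan-3-yl acetate F5. Stille coupling of F5 with tributyl(ethynyl)stannane (Pd(PPh3)4, DMF, rt) then delivers 15 with retention of the E geometry; the alkyl bromide does not react with the zerovalent palladium catalyst under these conditions.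

**Further compounds**
F1 | step 6 | (3aR,5R,6aR)-5-[(1S,3E)-1-(chloromethanesulfonyloxy)hex-3-en-1-yl]hexahydrofuro[3,2-b]furan-2(3H)-one | O=C1C[C@H]2O[C@@H]([C@@H](OS(=O)(=O)CCl)C/C=C/CC)C[C@H]2O1
F2 | step 8 | (2R,3R,5R)-5-[(1R,3E)-1-bromohex-3-en-1-yl]-2-[(2E)-5-(trimethylsilyl)pent-2-en-4-yn-1-yl]oxolan-3-ol | C[Si](C)(C)C#C/C=C/C[C@H]1O[C@@H]([C@H](Br)C/C=C/CC)C[C@H]1O
F3 | step 8 | (2R,3R,5R)-5-[(1R,3E)-1-bromohex-3-en-1-yl]-2-[(2E)-pent-2-en-4-yn-1-yl]oxolan-3-ol | C#C/C=C/C[C@H]1O[C@@H]([C@H](Br)C/C=C/CC)C[C@H]1O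
F4 | step 10 | (2R,3R,5R)-5-[(1R,3E)-1-bromohex-3-en-1-yl]-2-[(2E)-3-iodoprop-2-en-1-yl]oxolan-3-ol | I/C=C/C[C@H]1O[C@@H]([C@H](Br)C/C=C/CC)C[C@H]1O
F5 | step 10 | (2R,3R,5R)-5-[(1R,3E)-1-bromohex-3-en-1-yl]-2-[(2E)-3-iodoprop-2-en-1-yl]oxolan-3-yl acetate | I/C=C/C[C@H]1O[C@@H]([C@H](Br)C/C=C/CC)C[C@H]1OC(C)=O
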